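Retrosynthesis: the epoxide C–O bond and two acetates go first; the cyclohexenone is then cut at C2′–C3′ (carbinol carbon to vinyl CH) and C1′–C6′ (quaternary carbon to α-keto carbon), leaving a four-carbon 2-chloro-3-ethoxy-4-methylcyclobutanone and a two-carbon enol ether on the terpenoid; the decalin goes back to an acyclic epoxy enyne.
Enabling feature: C12 (the allylic carbon on C8, beside C7=C8) and the C9–C11 side chain can be joined through one oxygen into a temporary dihydropyran (ring atoms O, C12, C8, C9, C11, C1′); this makes C1′=C2′ a rigid exocyclic enol ether, its ring oxygen later becomes the epoxide oxygen, and C12 returns to a methyl group.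
Forward order: farnesyl enyne → rings A and B by radical epoxypolyene bicyclization → ene reaction and iodoetherification close the temporary pyran → strain-release [4+2] annulation builds the cyclohexenone → reductive opening of the pyran → epoxide closure and deacetylation.
Stereochemistry: the decalin centers come from one Sharpless epoxide; C1′ from axial attack on the pyran oxocarbenium ion; C2′ from the E enol acetate (anti iodocyclization, retentive copper coupling); C6′ from inversion in the final epoxide closure.
Key step: step 12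

Remark: drimane numbering is used (decalin C1–C10, C11 on C9, C12 on C8, C13 = the 4α carbon, C14 = 4β-CH3, C15 = 10β-CH3, β = the face of C15; all decalins are 5α-H, 9α-H); C1′–C6′ are the carbons of the new six-membered ring, C1′ being bonded to C11; 16 and 18 are used as stereoisomer mixtures because every stereocenter of 18 is erased later.

Step 1
Reactants: 1 (2E,6E)-farnesyl bromide; 2 lithium (trimethylsilyl)acetylide
Product: 3 trimethyl[(4E,8E)-5,9,13-trimethyltetradeca-4,8,12-trien-1-yn-1-yl]silane
Conditions: CuI (10 mol %), THF, −20 → 23 °C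
Reagents that add atoms: none
Why: Copper-catalyzed SN2 coupling of an alkynyl nucleophile with a primary allylic bromide (allylic alkynylation) should give the skipped enyne without touching the two E alkenes, and no stereocenter is formed.

Step 2
Reactants: 3 trimethyl[(4E,8E)-5,9,13-trimethyltetradeca-4,8,12-trien-1-yn-1-yl]silane
Product: 4 (2E,6E,10E)-2,6,10-trimethyl-14-(trimethylsilyl)tetradeca-2,6,10-trien-13-yn-1-ol
Conditions: SeO2 (0.1 equiv), salicylic acid (0.1 equiv), t-BuOOH (3 equiv), CH2Cl2, 23 °C
Reagents that add atoms: tert-butyl hydroperoxide (CC(C)(C)OO)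
Why: SeO2-catalyzed allylic oxidation (Riley oxidation by ene reaction and [2,3]-sigmatropic shift) should hydroxylate the E-methyl group of the most electron-rich, terminal trisubstituted alkene, as is known for farnesyl esters.

Step 3
Reactants: 4 (2E,6E,10E)-2,6,10-trimethyl-14-(trimethylsilyl)tetradeca-2,6,10-trien-13-yn-1-ol
Product: 6 [(2S,3S)-3-[(3E,7E)-3,7-dimethyl-11-(trimethylsilyl)undeca-3,7-dien-10-yn-1-yl]-2-methyloxiran-2-yl]methyl acetate, via epoxy alcohol 5 (not isolated)
Conditions: Ti(OiPr)4 (10 mol %), L-(+)-diethyl tartrate (12 mol %), t-BuOOH (1.5 equiv), 4 Å MS, CH2Cl2, −20 °C; then Ac2O, Et3N, DMAP (cat.), 0 °C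
Reagents that add atoms: tert-butyl hydroperoxide (CC(C)(C)OO); acetic anhydride (CC(=O)OC(C)=O)
Why: Sharpless asymmetric epoxidation with L-(+)-tartrate should deliver oxygen to one face of the E allylic alcohol and so set both epoxide centers as 2S,3S, and acetylation in the same flask protects the primary alcohol (the future C13 hydroxyl).

Step 4
Reactants: 6 [(2S,3S)-3-[(3E,7E)-3,7-dimethyl-11-(trimethylsilyl)undeca-3,7-dien-10-yn-1-yl]-2-methyloxiran-2-yl]methyl acetate
Product: 7 13-acetoxy-11-[(trimethylsilyl)ethynyl]drim-8(12)-en-3β-ol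
Conditions: Cp2TiCl2 (2.2 equiv), Mn dust (8 equiv), THF, 23 °C (6 added slowly); aq. NaH2PO4 work-up
Reagents that add atoms: none
Why: In this titanocene-mediated radical epoxypolyene cyclization, Cp2TiCl (trivalent titanium, formed from Cp2TiCl2 and Mn) opens the epoxide to the tertiary C4 radical, two 6-endo-trig closures through chair-like transition states form rings A and B as the trans-decalin, and the final C8 radical is trapped by titanium and loses a β-hydride to give the exocyclic alkene, so that every ring stereocenter is relayed from the epoxide (3β-OH retained, E-CH2OAc equatorial at C4, 5α-H, 9α-H, 10β-CH3).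

Step 5
Reactants: 7 13-acetoxy-11-[(trimethylsilyl)ethynyl]drim-8(12)-en-3β-ol
Product: 8 13-acetoxy-3β-[(imidazol-1-ylcarbonothioyl)oxy]-11-[(trimethylsilyl)ethynyl]drim-8(12)-ene
Conditions: 1,1′-thiocarbonyldiimidazole (3 equiv), DMAP (cat.), ClCH2CH2Cl, 80 °C
Reagents that add atoms: 1,1′-thiocarbonyldiimidazole (S=C(n1ccnc1)n1ccnc1)
Why: Acylation of the hindered 3β-alcohol with thiocarbonyldiimidazole gives the thiocarbonyl derivative needed for the Barton–McCombie deoxygenation and touches no stereocenter.

Step 6
Reactants: 8 13-acetoxy-3β-[(imidazol-1-ylcarbonothioyl)oxy]-11-[(trimethylsilyl)ethynyl]drim-8(12)-ene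
Product: 9 13-acetoxy-11-[(trimethylsilyl)ethynyl]drim-8(12)-ene
Conditions: Bu3SnH (2 equiv), AIBN (cat.), toluene, 100 °C
Reagents that add atoms: none
Why: Barton–McCombie radical deoxygenation should replace the C3 oxygen, which only served to start the cyclization, by hydrogen, because the secondary C3 radical is far from both π systems and is simply reduced by Bu3SnH.

Step 7
Reactants: 9 13-acetoxy-11-[(trimethylsilyl)ethynyl]drim-8(12)-ene
Product: 11 13-acetoxy-11-[(trimethylsilyl)ethynyl]drim-7-en-12-ol, via allylic hydroperoxide 10 (not isolated)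
Conditions: O2, tetraphenylporphyrin (cat.), visible light, CH2Cl2, 0 °C; then PPh3, 23 °C
Reagents that add atoms: dioxygen (O=O)
Why: The Schenck ene reaction of singlet oxygen with the 1,1-disubstituted alkene should abstract the axial 7α-hydrogen on the open α face, shift the double bond to C7=C8 and place the hydroperoxide on C12, and PPh3 reduces it to the allylic alcohol that will carry the temporary ring.

Step 8
Reactants: 11 13-acetoxy-11-[(trimethylsilyl)ethynyl]drim-7-en-12-ol
Product: 12 13-acetoxy-11-ethynyldrim-7-en-12-ol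
Conditions: Bu4NF (1.2 equiv), AcOH (1.2 equiv), THF, 0 °C
Reagents that add atoms: none
Why: Fluoride-mediated protodesilylation of the alkynylsilane, buffered with acetic acid so that the acetate is not cleaved, frees the terminal alkyne.

Step 9
Reactants: 12 13-acetoxy-11-ethynyldrim-7-en-12-ol
Product: 13 tricyclic (E)-iodo enol ether (oxygen bridges C12 and C1′, C1′=C2′H–I exocyclic)
Conditions: N-iodosuccinimide (1.2 equiv), CH2Cl2, 0 °C, dark
Reagents that add atoms: N-iodosuccinimide (O=C1CCC(=O)N1I)
Why: Electrophilic 6-exo-dig iodocyclization (iodoetherification of the alkynol) should add the C12 oxygen and iodine anti across the triple bond, which closes the dihydropyran and fixes the exocyclic iodoalkene as E (iodine trans to the ring oxygen).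

Step 10
Reactants: 13 tricyclic (E)-iodo enol ether
Product: 14 tricyclic (E)-enol acetate (C1′=C2′H–OAc, acetoxy trans to the ring oxygen)
Conditions: CuOAc (2 equiv), pyridine/DMF, 60 °C
Reagents that add atoms: copper acetate CuOAc (CC(=O)[O-].[Cu+])
Why: Ullmann-type vinylic substitution of the iodide by the copper carboxylate proceeds with retention of alkene geometry, so the acetoxy group is installed trans to the ring oxygen as required for the later trans relation of the two ring oxygens.

Step 11
Reactants: 15 chloroacetyl chloride; 16 ethyl prop-1-enyl ether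
Product: 18 2-chloro-3-ethoxy-4-methylcyclobutan-1-one (stereoisomer mixture), via chloroketene 17 (not isolated)
Conditions: Et3N (1.1 equiv, slow addition), 16 (5 equiv), hexane, 40 °C
Reagents that add atoms: none
Why: Dehydrochlorination gives chloroketene, whose thermal [2+2] cycloaddition with the enol ether joins the ketene carbonyl carbon to the nucleophilic β-carbon of the enol ether and therefore gives the 2-chloro-3-ethoxy-4-methyl substitution pattern needed.

Step 12
Reactants: 14 tricyclic (E)-enol acetate; 18 2-chloro-3-ethoxy-4-methylcyclobutan-1-one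
Product: 20 spiro chloro enone (1′S,2′R,6′R), via ethoxy ketone 19 (not isolated)
Conditions: SnCl4 (0.3 equiv), 18 (1.5 equiv), 4 Å MS, CH2Cl2, −78 → 0 °C
Reagents that add atoms: none
Why: Proposed new method: SnCl4 should open the donor–acceptor C2–C3 bond of cyclobutanone 18 (ethoxy-bearing C3, chlorine-bearing C2), releasing the four-ring strain as a 1,4-zwitterion whose ethoxy-oxocarbenium end (future C3′) is attacked by C2′ of enol ether 14 and whose tin chloro-enolate end (future C6′) then adds to the cyclic oxocarbenium ion formed at C1′, after which the β-ethoxy ketone 19 loses ethanol by acid-promoted β-elimination to give enone 20. The closest known reaction type is the Lewis-acid-promoted formal [4+2] cycloaddition of 3-alkoxycyclobutanones with silyl enol ethers and carbonyl compounds, extended here to an alkyl enol ether bearing an acyloxy group and to a 2-chlorocyclobutanone. The only ring closed is the cyclohexanone, by a 6-(enolendo)-exo-trig attack of the enolate on the C1′ oxocarbenium ion, the first bond being intermolecular. C1′ is controlled by the temporary dihydropyran, because the enolate must add axially to the half-chair oxocarbenium ion (ring atoms O, C12, C8, C9, C11, C1′), which is the α face and meets only the axial hydrogens on C9 and C12; C2′ is controlled by the E geometry of the enol acetate together with addition of both ends of the zwitterion to that same α face, which places the acetoxy group trans to the ring oxygen; C6′ is epimerizable and is drawn with chlorine trans to the ring oxygen, the arrangement needed in step 14. The step needs cleavage of the cyclobutanone on its chlorinated side (secured by the better stabilized chloro-enolate and the push–pull polarization of that bond), attack through C2′ and not C1′ (secured because only the ether oxygen on C1′ can stabilize the cation as a tertiary oxocarbenium ion while the acetoxy group on C2′ is a weak donor), and ring closure faster than proton loss or C1′–C2′ rotation (favored by the tight ion pair at low temperature).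

Step 13
Reactants: 20 spiro chloro enone (1′S,2′R,6′R)
Product: 21 13-acetoxy-11-[(1S,2R,6R)-2-acetoxy-6-chloro-4-methyl-5-oxo-1-(trimethylsilyloxy)cyclohex-3-en-1-yl]drim-7-ene
Conditions: Et3SiH (3 equiv), Me3SiOTf (1.2 equiv), 2,6-di-tert-butyl-4-methylpyridine (0.3 equiv), CH2Cl2, −78 → −40 °C; aq. NaHCO3
Reagents that add atoms: trimethylsilyl trifluoromethanesulfonate (C[Si](C)(C)OS(=O)(=O)C(F)(F)F)
Why: Ionic hydrogenolysis of an allylic ether: silylation of the ring oxygen lets the C12–O bond ionize to the C12–C8–C7 allyl cation, which Et3SiH reduces at the unhindered primary terminus C12, so that the C8 methyl group and the C7=C8 alkene of the target are restored, the tether oxygen stays on C1′ as its trimethylsilyl ether and no stereocenter changes.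

Step 14
Reactants: 21 13-acetoxy-11-[(1S,2R,6R)-2-acetoxy-6-chloro-4-methyl-5-oxo-1-(trimethylsilyloxy)cyclohex-3-en-1-yl]drim-7-ene
Product: 23 Epoxypholamin B, via chlorohydrin 22 (not isolated)
Conditions: K2CO3 (3 equiv), MeOH, 0 → 23 °C
Reagents that add atoms: none
Why: Methanolysis of the silyl ether frees the tertiary C1′ alkoxide, which displaces the anti chloride at C6′ (Darzens-type halohydrin closure, inversion at C6′, retention at C1′) to form the epoxide, and the same K2CO3/MeOH removes both acetates by transesterification, while a C6′ epimer would first equilibrate through the enolate.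

Compound list
1 | (2E,6E)-farnesyl bromide, (2E,6E)-1-bromo-3,7,11-trimethyldodeca-2,6,10-triene | CC(C)=CCC/C(C)=C/CC/C(C)=C/CBr | starting material
2 | lithium (trimethylsilyl)acetylide, LiC≡CSiMe3 | [Li+].[C-]#C[Si](C)(C)C | starting material
3 | trimethyl[(4E,8E)-5,9,13-trimethyltetradeca-4,8,12-trien-1-yn-1-yl]silane | C[Si](C)(C)C#CC/C=C(\C)CC/C=C(\C)CCC=C(C)C | intermediate
4 | (2E,6E,10E)-2,6,10-trimethyl-14-(trimethylsilyl)tetradeca-2,6,10-trien-13-yn-1-ol | C[Si](C)(C)C#CC/C=C(\C)CC/C=C(\C)CC/C=C(\C)CO | intermediate
5 | [(2S,3S)-3-[(3E,7E)-3,7-dimethyl-11-(trimethylsilyl)undeca-3,7-dien-10-yn-1-yl]-2-methyloxiran-2-yl]methanol | C[Si](C)(C)C#CC/C=C(\C)CC/C=C(\C)CC[C@@H]1O[C@@]1(C)CO | intermediate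
6 | [(2S,3S)-3-[(3E,7E)-3,7-dimethyl-11-(trimethylsilyl)undeca-3,7-dien-10-yn-1-yl]-2-methyloxiran-2-yl]methyl acetate | C[Si](C)(C)C#CC/C=C(\C)CC/C=C(\C)CC[C@@H]1O[C@@]1(C)COC(C)=O | intermediate
7 | 13-acetoxy-11-[(trimethylsilyl)ethynyl]drim-8(12)-en-3β-ol (4α-CH2OAc, 4β-CH3, 5α-H, 9α-H, 10β-CH3) | C[Si](C)(C)C#CC[C@H]3C(=C)CC[C@H]4[C@](C)(COC(C)=O)[C@@H](O)CC[C@]34C | intermediate
8 | 13-acetoxy-3β-[(imidazol-1-ylcarbonothioyl)oxy]-11-[(trimethylsilyl)ethynyl]drim-8(12)-ene | C[Si](C)(C)C#CC[C@H]3C(=C)CC[C@H]4[C@](C)(COC(C)=O)[C@@H](OC(=S)n1ccnc1)CC[C@]34C | intermediate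
9 | 13-acetoxy-11-[(trimethylsilyl)ethynyl]drim-8(12)-ene | C[Si](C)(C)C#CC[C@H]3C(=C)CC[C@H]4[C@](C)(COC(C)=O)CCC[C@]34C | intermediate
10 | 13-acetoxy-12-hydroperoxy-11-[(trimethylsilyl)ethynyl]drim-7-ene | C[Si](C)(C)C#CC[C@H]3C(COO)=CC[C@H]4[C@](C)(COC(C)=O)CCC[C@]34C | intermediate
11 | 13-acetoxy-11-[(trimethylsilyl)ethynyl]drim-7-en-12-ol | C[Si](C)(C)C#CC[C@H]3C(CO)=CC[C@H]4[C@](C)(COC(C)=O)CCC[C@]34C | intermediate
12 | 13-acetoxy-11-ethynyldrim-7-en-12-ol | C#CC[C@H]3C(CO)=CC[C@H]4[C@](C)(COC(C)=O)CCC[C@]34C | intermediate
13 | tricyclic (E)-iodo enol ether: 13-acetoxydrim-7-ene in which oxygen links C12 to C1′ (ring O–C12–C8–C9–C11–C1′) and C1′=C2′H–I is exocyclic, iodine trans to the ring oxygen | I/C=C1/OCC2=CC[C@H]3[C@](C)(COC(C)=O)CCC[C@]3(C)[C@H]2C1 | intermediate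
14 | tricyclic (E)-enol acetate: as 13 with acetoxy in place of iodine, acetoxy trans to the ring oxygen | CC(=O)O/C=C1/OCC2=CC[C@H]3[C@](C)(COC(C)=O)CCC[C@]3(C)[C@H]2C1 | intermediate
15 | chloroacetyl chloride | ClCC(Cl)=O | starting material
16 | ethyl prop-1-enyl ether (E/Z mixture) | CCOC=CC | starting material
17 | chloroketene | ClC=C=O | intermediate
18 | 2-chloro-3-ethoxy-4-methylcyclobutan-1-one (stereoisomer mixture) | CCOC1C(C)C(=O)C1Cl | intermediate
19 | spiro β-ethoxy ketone: 2′-acetoxy-6′-chloro-3′-ethoxy-4′-methylcyclohexan-5′-one spiro-fused at C1′ to the pyran of 14 (1′S,2′R,6′R; epimer mixture at C3′ and C4′) | CC1C(OCC)[C@@H](OC(C)=O)[C@@]2(C[C@H]3C(=CC[C@H]4[C@](C)(COC(C)=O)CCC[C@]34C)CO2)[C@@H](Cl)C1=O | intermediate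
20 | spiro chloro enone (1′S,2′R,6′R): 2′-acetoxy-6′-chloro-4′-methylcyclohex-3′-en-5′-one spiro-fused at C1′ to the pyran (O–C12–C8–C9–C11–C1′); C6′ on the α face, acetoxy and chlorine trans to the ring oxygen | CC1=C[C@@H](OC(C)=O)[C@@]2(C[C@H]3C(=CC[C@H]4[C@](C)(COC(C)=O)CCC[C@]34C)CO2)[C@@H](Cl)C1=O | intermediate
21 | 13-acetoxy-11-[(1S,2R,6R)-2-acetoxy-6-chloro-4-methyl-5-oxo-1-(trimethylsilyloxy)cyclohex-3-en-1-yl]drim-7-ene | CC1=C[C@@H](OC(C)=O)[C@](C[C@H]3C(C)=CC[C@H]4[C@](C)(COC(C)=O)CCC[C@]34C)(O[Si](C)(C)C)[C@@H](Cl)C1=O | intermediate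
22 | 13-acetoxy-11-[(1S,2R,6R)-2-acetoxy-6-chloro-1-hydroxy-4-methyl-5-oxocyclohex-3-en-1-yl]drim-7-ene | CC1=C[C@@H](OC(C)=O)[C@](C[C@H]3C(C)=CC[C@H]4[C@](C)(COC(C)=O)CCC[C@]34C)(O)[C@@H](Cl)C1=O | intermediate
23 | Epoxypholamin B, (1S,5R,6S)-5-hydroxy-6-(13-hydroxydrim-7-en-11-yl)-3-methyl-7-oxabicyclo[4.1.0]hept-3-en-2-one | CC1=C[C@@H](O)[C@]2(C[C@H]3C(C)=CC[C@H]4[C@](C)(CO)CCC[C@]34C)O[C@@H]2C1=O | target

Total step count: 14. Longest linear sequence: 13 steps (steps 1–10 and 12–14, from 1); step 11 is a one-step side branch.

Steps most likely to fail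

1. Step 12 (Proposed new method). What may go wrong: cleavage of the cyclobutanone on its methyl-bearing side, loss of a proton or of the allyl group from the intermediate oxocarbenium ion before ring closure, rotation about C1′–C2′ that scrambles the carbinol center, or Lewis-acid rearrangement of the allyl vinyl ether. Fallback with known reactions, run stepwise; it sets out from 18 and 14 and returns at 20. Acid-catalyzed methanolysis of 18 (HCl, MeOH) should open the ring to the keto acetal 1-chloro-4,4-dimethoxy-3-methylbutan-2-one F1. BF3·OEt2-catalyzed addition of this acetal to enol ether 14 at −78 °C (acetal–enol ether addition, the cation being captured by methoxide) should give the mixed methyl ketal F2. TiCl4 with iPr2NEt (soft enolization of the chloromethyl ketone, ionization of the ketal, intramolecular Mukaiyama-type addition with the same axial attack) should close the ring to the β-methoxy ketone F3, which loses methanol with p-TsOH to rejoin the route at 20.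

2. Step 13. What may go wrong: hydride transfer to the silyl-activated ketone or enone, hydride delivery to C7 (which leaves the exocyclic alkene), or failure of the hindered ether oxygen to ionize. Fallback; it sets out from 20 and returns at 22. Me2BBr (CH2Cl2, −78 °C) should cleave the allylic C12–O bond to the allylic bromide with free tertiary alcohol F4. Pd(PPh3)4 (cat.) with Bu3SnH then reduces the allylic bromide through the π-allyl complex, with hydride delivery to the primary terminus, to give chlorohydrin 22, which is carried into step 14.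

3. Step 14. What may go wrong: retro-aldol opening of the tertiary alkoxide before it closes, base-induced opening or aromatization of the epoxy enone, Payne-type migration of the epoxide, or slow methanolysis of the hindered C13 acetate. Fallback; it sets out from 21 and returns at 23. Et3N·3HF (MeCN, 0 °C) removes the silyl group to give 22, which is isolated. Ag2O (CH2Cl2, 4 Å MS) closes the epoxide under neutral, halophilic conditions to the epoxy diacetate F5. Immobilized Candida antarctica lipase B in pH 7 buffer/acetone then hydrolyzes both acetates to 23.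

Further compounds
F1 | step 12 | 1-chloro-4,4-dimethoxy-3-methylbutan-2-one | COC(OC)C(C)C(=O)CCl
F2 | step 12 | mixed methyl ketal: 1′-methoxy pyran of 14 carrying at C1′ the chain CH(OAc)–CH(OMe)–CH(CH3)–CO–CH2Cl (2′R; mixture at the other new centers) | COC(C(C)C(=O)CCl)[C@@H](OC(C)=O)C1(OC)C[C@H]2C(=CC[C@H]3[C@](C)(COC(C)=O)CCC[C@]23C)CO1
F3 | step 12 | spiro β-methoxy ketone, the 3′-methoxy analogue of 19 | CC1C(OC)[C@@H](OC(C)=O)[C@@]2(C[C@H]3C(=CC[C@H]4[C@](C)(COC(C)=O)CCC[C@]34C)CO2)[C@@H](Cl)C1=O
F4 | step 13 | 13-acetoxy-12-bromo-11-[(1S,2R,6R)-2-acetoxy-6-chloro-1-hydroxy-4-methyl-5-oxocyclohex-3-en-1-yl]drim-7-ene | CC1=C[C@@H](OC(C)=O)[C@](C[C@H]3C(CBr)=CC[C@H]4[C@](C)(COC(C)=O)CCC[C@]34C)(O)[C@@H](Cl)C1=O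
F5 | step 14 | Epoxypholamin B diacetate (5-O-acetyl, 13-O-acetyl) | CC1=C[C@@H](OC(C)=O)[C@]2(C[C@H]3C(C)=CC[C@H]4[C@](C)(COC(C)=O)CCC[C@]34C)O[C@@H]2C1=O
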